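**Plan**

Numbering of each half: ring A = arene C4a, C5(H), C6(CH3), C7(OH), C8 (biaryl carbon), C8a; ring B = C1(H)(CH3)–C2H2–C3H2–C4(H)(iPr), closed through C4a and C8a.
Retrosynthesis: the C8–C8' bond is cut first (oxidative coupling of two identical phenols at their only free ortho carbon). In the monomer, C1–C2 and C3–C4 are then cut together, which lifts the C2–C3 unit out of ring B.
Enabling feature: C1 and C4 are benzylic carbons on the neighbouring arene carbons C8a and C4a, and C4 is para to O7. With C4 as an aryl ketone carbonyl and C1 as the CH2 of an ortho ethyl group, light turns ring A into the hydroxy-o-quinodimethane C1=C8a–C4a=C4, whose termini take up an acrylate C=C (C2–C3) in one [4+2] event.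
Forward: ring A is bought; acylation para to OMe (C4), ortho C–H ethylation (C1), photoenolization/Diels–Alder (ring B), removal of the ester and hydroxyl helpers as CO2 and water, hydrogenation, O-demethylation, and dimerisation last, since a C8 substituent would clash with the outward C1 methyl of the diene.
Stereochemistry: C1 comes from the diene face left open by the TADDOLate–titanium template in the key step; C4 from matched, catalyst-controlled hydrogenation anti to the C1 methyl; both halves arise from one enantiopure monomer.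

Key step: step 3

Assumption: the sense of the biaryl axis is not defined in the target, so whichever axial diastereomer (or mixture) the coupling of the (S,S) monomer gives is taken as the target.

Step 1
Reactants: 1 2-methylanisole; 2 2-methylpropanoyl chloride
Product: 3 1-(4-methoxy-3-methylphenyl)-2-methylpropan-1-one
Conditions: AlCl3 (1.2 equiv), CH2Cl2, 0 °C to rt
Reagents that add atoms: none
Why: Friedel–Crafts acylation, in which the methoxy group directs the acylium ion to its para position (C4a of the target), which is also the least hindered site.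

Step 2
Reactants: 3 1-(4-methoxy-3-methylphenyl)-2-methylpropan-1-one; 4 ethene
Product: 5 1-(2-ethyl-4-methoxy-5-methylphenyl)-2-methylpropan-1-one
Conditions: RuH2(CO)(PPh3)3 (5 mol %), ethene (7 bar), toluene, 135 °C
Reagents that add atoms: none
Why: Murai reaction (ruthenium-catalysed, ketone-directed ortho-C–H addition to an olefin), in which the carbonyl oxygen guides ruthenium into the ortho C–H bond and only the ortho position not flanked by the ring methyl is reached, so a single ethyl group enters at C8a.

Step 3
Reactants: 5 1-(2-ethyl-4-methoxy-5-methylphenyl)-2-methylpropan-1-one; 6 prop-2-enyl prop-2-enoate (allyl acrylate)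
Product: 8 prop-2-enyl (1R,2R,4S)-1-hydroxy-6-methoxy-4,7-dimethyl-1-(propan-2-yl)-1,2,3,4-tetrahydronaphthalene-2-carboxylate, via titanium-bound (E,E)-hydroxy-o-quinodimethane 7 (not isolated)
Conditions: Ti(OiPr)4 (1.2 equiv), (R,R)-TADDOL (1.3 equiv), toluene, hν 366 nm, −20 °C
Reagents that add atoms: none
Why: Proposed new method: light excites the titanium-bound ketone, a 1,5-hydrogen shift from the ortho-ethyl CH2 to the carbonyl oxygen gives the (E,E)-hydroxy-o-quinodimethane 7 as a titanium dienolate (oxygen and methyl both outward), and the same TADDOLate–titanium centre holds the acrylate carbonyl, so that the [4+2] cycloaddition runs inside a chiral template. The closest known reaction types are the titanium-alkoxide-templated photoenolization/Diels–Alder reaction of o-alkylbenzaldehydes with enones, including its TADDOLate enantioselective form, and the untemplated photoenolization/Diels–Alder reaction of o-alkyl aryl ketones with acrylates; the enantioselective form has not been shown for an o-ethyl aryl isopropyl ketone with an acrylate. Ring B closes by an intermolecular suprafacial [4+2] cycloaddition in which C1–C2 and C3–C4 form on the same face of the diene. The carbinol centre (target C4) and the ester centre (target C3) are fixed by the Ti–O/C=O chelate (ester carbon next to the carbinol and cis to the hydroxyl, endo), and the methyl centre (target C1) by the outward (E) methyl together with the diene face that the ligand leaves open; the (R,R)-ligand is assumed to give 4S in 8, and the (S,S)-ligand is taken if the sense is the opposite. The step needs regioselectivity, secured by the chelate and by the polarisation of the dienol (nucleophilic CH–CH3 terminus to the acrylate β-carbon), E geometry at C1, secured because an inward methyl would clash with the inward isopropyl group, and face selectivity, which only the ligand can give because the diene is flat. Only the methyl-bearing centre has to last, since the carbinol and ester centres are removed in step 5.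

Step 4
Reactants: 8 prop-2-enyl (1R,2R,4S)-1-hydroxy-6-methoxy-4,7-dimethyl-1-(propan-2-yl)-1,2,3,4-tetrahydronaphthalene-2-carboxylate
Product: 9 (1R,2R,4S)-1-hydroxy-6-methoxy-4,7-dimethyl-1-(propan-2-yl)-1,2,3,4-tetrahydronaphthalene-2-carboxylic acid
Conditions: Pd(PPh3)4 (5 mol %), morpholine (5 equiv), THF, rt; then aq. NaH2PO4
Reagents that add atoms: none
Why: Tsuji–Trost deallylation, in which zerovalent palladium ionises the allyl ester and morpholine traps the π-allyl unit, so the acid is freed under near-neutral conditions that avoid retro-aldol opening of the tertiary β-hydroxy ester.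

Step 5
Reactants: 9 (1R,2R,4S)-1-hydroxy-6-methoxy-4,7-dimethyl-1-(propan-2-yl)-1,2,3,4-tetrahydronaphthalene-2-carboxylic acid
Product: 11 (1S)-7-methoxy-1,6-dimethyl-4-(propan-2-yl)-1,2-dihydronaphthalene, via cis-fused β-lactone 10 (not isolated)
Conditions: PhSO2Cl (2 equiv), pyridine, 0 °C to rt; then 90 °C
Reagents that add atoms: none
Why: Decarboxylative dehydration of a β-hydroxy acid through its β-lactone, in which sulfonyl activation of the carboxyl, ring closure by the cis tertiary hydroxyl and thermal [2+2] cycloreversion with loss of CO2 (eased by the p-methoxyaryl tertiary carbon) place the double bond at C3=C4 and leave C1 untouched.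

Step 6
Reactants: 11 (1S)-7-methoxy-1,6-dimethyl-4-(propan-2-yl)-1,2-dihydronaphthalene
Product: 12 (1S,4S)-7-methoxy-1,6-dimethyl-4-(propan-2-yl)-1,2,3,4-tetrahydronaphthalene (cis)
Conditions: [Ir(cod)(tBu-PHOX)]BArF (2 mol %, matched enantiomer), H2 (50 bar), CH2Cl2, rt
Reagents that add atoms: none
Why: Iridium P,N-ligand-catalysed asymmetric hydrogenation of an unfunctionalised trisubstituted aryl alkene, in which H2 should add to C3=C4 on the face anti to the pseudoaxial C1 methyl, the substrate's own bias, which the matched ligand enantiomer reinforces, so that C4 is set cis to C1.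

Step 7
Reactants: 12 (1S,4S)-7-methoxy-1,6-dimethyl-4-(propan-2-yl)-1,2,3,4-tetrahydronaphthalene
Product: 13 (5S,8S)-3,8-dimethyl-5-(propan-2-yl)-5,6,7,8-tetrahydronaphthalen-2-ol ((1S,4S)-7-hydroxycalamenene)
Conditions: BBr3 (1.5 equiv), CH2Cl2, −78 to 0 °C; then H2O
Reagents that add atoms: none
Why: Lewis-acid ether cleavage, in which BBr3 binds the methoxy oxygen and bromide removes the methyl group by SN2 attack, a reaction that does not touch the benzylic stereocentres.

Step 8
Reactants: 13 (5S,8S)-3,8-dimethyl-5-(propan-2-yl)-5,6,7,8-tetrahydronaphthalen-2-ol (two molecules)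
Product: 14 (5S,5'S,8S,8'S)-3,3',8,8'-tetramethyl-5,5'-di(propan-2-yl)-5,5',6,6',7,7',8,8'-octahydro-[1,1'-binaphthalene]-2,2'-diol (target)
Conditions: [Cu(OH)(TMEDA)]2Cl2 (10 mol %), O2 (1 atm), CH2Cl2, rt
Reagents that add atoms: none
Why: Copper-catalysed aerobic oxidative phenol coupling (ortho–ortho dimerisation of phenoxyl/copper phenoxide species), well known for 2,4,5-trialkylphenols and 3-alkyl-5,6,7,8-tetrahydro-2-naphthols, in which C8 is the only free ortho position and the para carbon C4a is substituted, so C–C bond formation can only give the 8,8'-dimer and the enantiopure monomer can only give the (S,S,S,S) compound.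

**Compound list**

1 | 2-methylanisole (1-methoxy-2-methylbenzene) | COc1ccccc1C | starting material
2 | 2-methylpropanoyl chloride (isobutyryl chloride) | CC(C)C(Cl)=O | starting material
3 | 1-(4-methoxy-3-methylphenyl)-2-methylpropan-1-one | CC(C)C(=O)c1ccc(OC)c(C)c1 | intermediate
4 | ethene | C=C | starting material
5 | 1-(2-ethyl-4-methoxy-5-methylphenyl)-2-methylpropan-1-one | CCc1cc(OC)c(C)cc1C(=O)C(C)C | intermediate
6 | prop-2-enyl prop-2-enoate (allyl acrylate) | C=CC(=O)OCC=C | starting material
7 | (E,E)-hydroxy-o-quinodimethane, 1-[6-ethylidene-4-methoxy-3-methylcyclohexa-2,4-dien-1-ylidene]-2-methylpropan-1-ol, hydroxyl and methyl both outward (drawn as the free dienol; bound to titanium through oxygen in the flask) | C/C=C1\C=C(OC)C(C)=C/C1=C(\O)C(C)C | intermediate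
8 | prop-2-enyl (1R,2R,4S)-1-hydroxy-6-methoxy-4,7-dimethyl-1-(propan-2-yl)-1,2,3,4-tetrahydronaphthalene-2-carboxylate (hydroxyl, ester and C4 methyl all cis) | Cc1cc2c(cc1OC)[C@@H](C)C[C@@H](C(=O)OCC=C)[C@]2(O)C(C)C | intermediate
9 | (1R,2R,4S)-1-hydroxy-6-methoxy-4,7-dimethyl-1-(propan-2-yl)-1,2,3,4-tetrahydronaphthalene-2-carboxylic acid | Cc1cc2c(cc1OC)[C@@H](C)C[C@@H](C(=O)O)[C@]2(O)C(C)C | intermediate
10 | cis-fused β-lactone of 9 (oxetan-2-one closed between the C2 carboxyl and the C1 oxygen, configuration as in 9) | Cc1cc2c(cc1OC)[C@@H](C)C[C@H]3C(=O)O[C@@]23C(C)C | intermediate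
11 | (1S)-7-methoxy-1,6-dimethyl-4-(propan-2-yl)-1,2-dihydronaphthalene | Cc1cc2c(cc1OC)[C@@H](C)CC=C2C(C)C | intermediate
12 | (1S,4S)-7-methoxy-1,6-dimethyl-4-(propan-2-yl)-1,2,3,4-tetrahydronaphthalene (cis) | Cc1cc2c(cc1OC)[C@@H](C)CC[C@H]2C(C)C | intermediate
13 | (5S,8S)-3,8-dimethyl-5-(propan-2-yl)-5,6,7,8-tetrahydronaphthalen-2-ol | Cc1cc2c(cc1O)[C@@H](C)CC[C@H]2C(C)C | intermediate
14 | (5S,5'S,8S,8'S)-3,3',8,8'-tetramethyl-5,5'-di(propan-2-yl)-5,5',6,6',7,7',8,8'-octahydro-[1,1'-binaphthalene]-2,2'-diol | Cc1cc2c(c(-c3c(O)c(C)cc4c3[C@@H](C)CC[C@H]4C(C)C)c1O)[C@@H](C)CC[C@H]2C(C)C | target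

**Count**

Total steps: 8. Longest linear sequence: 8 steps (1 to 14).

**Steps most likely to fail**

Step 3. What may go wrong: weak discrimination of the two diene faces by the titanium template (the inward isopropyl group twists the dienol), or return of the dienol to ketone 5 by 1,5-hydrogen shift faster than cycloaddition. The fallback uses known chemistry and replaces asymmetric catalysis by resolution. It sets out from 5: the untemplated photoenolization/Diels–Alder reaction with 6 (366 nm, toluene, no titanium, no ligand) should give the racemic endo adduct, racemic prop-2-enyl (1R*,2R*,4S*)-1-hydroxy-6-methoxy-4,7-dimethyl-1-(propan-2-yl)-1,2,3,4-tetrahydronaphthalene-2-carboxylate F1. Deallylation with Pd(PPh3)4 and morpholine should give the racemic acid F2. Crystallisation with 1-phenylethylamine (the enantiomer that crystallises the wanted acid) should give the less soluble diastereomeric salt, 1-phenylethylammonium (1R,2R,4S)-1-hydroxy-6-methoxy-4,7-dimethyl-1-(propan-2-yl)-1,2,3,4-tetrahydronaphthalene-2-carboxylate F3. Acidification comes back to the route at 9.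

Step 8. What may go wrong: C–C coupling at the hindered C8 is outrun by C–O coupling, by further oxidation of the biphenol, or by hydrogen loss at the para benzylic C4–H (quinone methide formation), which would also erase C4. The fallback replaces the oxidative coupling by a cross-coupling of two pre-functionalised halves and sets out from 12. Bromination ortho to the methoxy group (NBS, MeCN) should give (5S,8S)-1-bromo-2-methoxy-3,8-dimethyl-5-(propan-2-yl)-5,6,7,8-tetrahydronaphthalene F4. Miyaura-type borylation of half of it (pinacolborane, Et3N, PdCl2(MeCN)2/SPhos, dioxane, 110 °C) should give the pinacol boronate, 2-[(5S,8S)-2-methoxy-3,8-dimethyl-5-(propan-2-yl)-5,6,7,8-tetrahydronaphthalen-1-yl]-4,4,5,5-tetramethyl-1,3,2-dioxaborolane F5. Suzuki–Miyaura coupling of F4 with F5 (Pd2(dba)3/SPhos, K3PO4, toluene/H2O, 110 °C) should give the dimer bis(methyl ether), (5S,5'S,8S,8'S)-2,2'-dimethoxy-3,3',8,8'-tetramethyl-5,5'-di(propan-2-yl)-5,5',6,6',7,7',8,8'-octahydro-1,1'-binaphthalene F6. BBr3 comes back to the route at 14.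

Step 6. What may go wrong: poor facial selectivity even when catalyst and substrate bias are matched, or incomplete reduction of the isopropyl-bearing alkene. The fallback sets C4 by 1,2-induction from the ester centre made in the key step instead of by hydrogenation, and sets out from 8. Ionic hydrogenation (Et3SiH, CF3CO2H, CH2Cl2, −40 to 0 °C) should deliver hydride to the benzylic cation anti to the neighbouring pseudoaxial ester and give prop-2-enyl (1R,2R,4S)-6-methoxy-4,7-dimethyl-1-(propan-2-yl)-1,2,3,4-tetrahydronaphthalene-2-carboxylate F7. Deallylation (Pd(PPh3)4, morpholine) should give (1R,2R,4S)-6-methoxy-4,7-dimethyl-1-(propan-2-yl)-1,2,3,4-tetrahydronaphthalene-2-carboxylic acid F8. Photoredox hydrodecarboxylation (9-mesityl-10-phenylacridinium tetrafluoroborate as catalyst, PhSSPh, iPr2NEt, CF3CH2OH, 450 nm) comes back to the route at 12.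

**Further compounds**

F1 | step 3 | racemic prop-2-enyl (1R*,2R*,4S*)-1-hydroxy-6-methoxy-4,7-dimethyl-1-(propan-2-yl)-1,2,3,4-tetrahydronaphthalene-2-carboxylate | Cc1cc2c(cc1OC)[C@@H](C)C[C@@H](C(=O)OCC=C)[C@]2(O)C(C)C.Cc1cc2c(cc1OC)[C@H](C)C[C@H](C(=O)OCC=C)[C@@]2(O)C(C)C
F2 | step 3 | racemic (1R*,2R*,4S*)-1-hydroxy-6-methoxy-4,7-dimethyl-1-(propan-2-yl)-1,2,3,4-tetrahydronaphthalene-2-carboxylic acid | Cc1cc2c(cc1OC)[C@@H](C)C[C@@H](C(=O)O)[C@]2(O)C(C)C.Cc1cc2c(cc1OC)[C@H](C)C[C@H](C(=O)O)[C@@]2(O)C(C)C
F3 | step 3 | 1-phenylethylammonium (1R,2R,4S)-1-hydroxy-6-methoxy-4,7-dimethyl-1-(propan-2-yl)-1,2,3,4-tetrahydronaphthalene-2-carboxylate (the structure does not show the hand of the amine) | Cc1cc2c(cc1OC)[C@@H](C)C[C@@H](C(=O)[O-])[C@]2(O)C(C)C.CC([NH3+])c1ccccc1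
F4 | step 8 | (5S,8S)-1-bromo-2-methoxy-3,8-dimethyl-5-(propan-2-yl)-5,6,7,8-tetrahydronaphthalene | Cc1cc2c(c(Br)c1OC)[C@@H](C)CC[C@H]2C(C)C
F5 | step 8 | 2-[(5S,8S)-2-methoxy-3,8-dimethyl-5-(propan-2-yl)-5,6,7,8-tetrahydronaphthalen-1-yl]-4,4,5,5-tetramethyl-1,3,2-dioxaborolane | Cc1cc2c(c(B3OC(C)(C)C(C)(C)O3)c1OC)[C@@H](C)CC[C@H]2C(C)C
F6 | step 8 | (5S,5'S,8S,8'S)-2,2'-dimethoxy-3,3',8,8'-tetramethyl-5,5'-di(propan-2-yl)-5,5',6,6',7,7',8,8'-octahydro-1,1'-binaphthalene | Cc1cc2c(c(-c3c(OC)c(C)cc4c3[C@@H](C)CC[C@H]4C(C)C)c1OC)[C@@H](C)CC[C@H]2C(C)C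
F7 | step 6 | prop-2-enyl (1R,2R,4S)-6-methoxy-4,7-dimethyl-1-(propan-2-yl)-1,2,3,4-tetrahydronaphthalene-2-carboxylate | Cc1cc2c(cc1OC)[C@@H](C)C[C@@H](C(=O)OCC=C)[C@H]2C(C)C
F8 | step 6 | (1R,2R,4S)-6-methoxy-4,7-dimethyl-1-(propan-2-yl)-1,2,3,4-tetrahydronaphthalene-2-carboxylic acid | Cc1cc2c(cc1OC)[C@@H](C)C[C@@H](C(=O)O)[C@H]2C(C)C
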